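Ring A is the benzene ring of the dihydrobenzofuran, ring B the guaiacyl ring on C2.
Retrosynthesis: remove the benzyl ether; cut the furan ring of the benzofuran at O1–C2 and C3–C3a into a ring A aryl alkyne and an ortho-iodophenol from eugenol; cut the dihydrofuran O1–C2 bond; cut the C3–CH2OH bond together with the oxygen on C2, back to an E-stilbene and two formaldehyde molecules; cut the stilbene aryl–vinyl bond (Heck).
Enabling feature: the hydroxymethyl carbon on C3 and the oxygen on C2 form an O–C2–C3–CH2–O array, a 1,3-dioxygenated unit that formaldehyde can lay across the stilbene double bond because the para-oxygenated ring B carries the positive charge at C2.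
Forward: Heck coupling joins rings A and B; the Prins step closes a temporary 1,3-dioxane; demesylation and acid exchange it for the dihydrofuran ring; the bromide becomes an alkyne; the benzofuran ring closes last; hydrogenolysis ends the route.
Stereochemistry: C3 (R) comes from the chiral acid in the Prins step; C2 (S) is set trans to C3 when the ring A phenol closes onto the benzylic cation.

Key step: step 5

Assumption: the sense of induction of the confined acid on a stilbene cannot be derived from the styrene cases, so the catalyst enantiomer that leads to the 4R,5R dioxane is chosen by a test reaction.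

Step 1
Reactants: 1 4-(benzyloxy)-3-methoxybenzaldehyde
Product: 2 1-(benzyloxy)-4-ethenyl-2-methoxybenzene (4-benzyloxy-3-methoxystyrene)
Conditions: Ph3PCH3Br, KOtBu, THF, 0 °C to rt
Reagents that add atoms: methyltriphenylphosphonium bromide, C[P+](c1ccccc1)(c1ccccc1)c1ccccc1.[Br-]
Why: Wittig methylenation of an aryl aldehyde with the non-stabilised ylide is reliable and leaves the benzyl and methyl ethers untouched.

Step 2
Reactants: 3 4-bromo-2-methoxyphenol
Product: 4 4-bromo-2-iodo-6-methoxyphenol
Conditions: NIS, TsOH·H2O (cat.), MeCN, 0 °C to rt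
Reagents that add atoms: N-iodosuccinimide, O=C1CCC(=O)N1I
Why: Electrophilic aromatic iodination is directed by the free hydroxyl group, whose para position is blocked by bromine, so iodine should enter the one open ortho position.

Step 3
Reactants: 4 4-bromo-2-iodo-6-methoxyphenol
Product: 5 4-bromo-2-iodo-6-methoxyphenyl methanesulfonate
Conditions: MsCl, Et3N, CH2Cl2, 0 °C
Reagents that add atoms: methanesulfonyl chloride, CS(=O)(=O)Cl
Why: O-sulfonylation of the phenol installs a small, acid-stable, electron-withdrawing group that later makes ring A the poorer cation stabiliser, and doing it before the olefination avoids exposing an ortho-formyl mesylate to base.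

Step 4
Reactants: 5 4-bromo-2-iodo-6-methoxyphenyl methanesulfonate; 2 1-(benzyloxy)-4-ethenyl-2-methoxybenzene
Product: 6 2-[(E)-2-(4-benzyloxy-3-methoxyphenyl)ethenyl]-4-bromo-6-methoxyphenyl methanesulfonate
Conditions: Pd(OAc)2 (5 mol %), nBu4NCl, NaHCO3, DMF, 60 °C
Reagents that add atoms: none
Why: A Mizoroki–Heck reaction under ligand-free phase-transfer conditions engages the C–I bond well before the C–Br bond and, through syn insertion and syn β-hydride elimination, should give the E-stilbene.

Step 5
Reactants: 6 2-[(E)-2-(4-benzyloxy-3-methoxyphenyl)ethenyl]-4-bromo-6-methoxyphenyl methanesulfonate; 7 formaldehyde (as paraformaldehyde; two molecules are taken up)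
Product: 8 2-[(4R,5R)-4-(4-benzyloxy-3-methoxyphenyl)-1,3-dioxan-5-yl]-4-bromo-6-methoxyphenyl methanesulfonate (trans-4,5-diaryl-1,3-dioxane)
Conditions: (CH2O)n (5 equiv), confined chiral imino-imidodiphosphate acid (BINOL-derived, 3,3′-diaryl, N-triflyl; 5 mol %), CHCl3–cyclohexane, 25 °C
Reagents that add atoms: none
Why: Proposed new method: the chiral acid protonates a formaldehyde oligomer, and the ion-paired oxocarbenium attacks the alkene carbon bonded to ring A while positive charge builds on the carbon bonded to ring B; the closest known reactions are the catalytic asymmetric Prins reaction of styrenes with paraformaldehyde under confined imino-imidodiphosphate acids, not yet extended to stilbenes, and the classical Prins dioxane synthesis from anethole-type alkenes. The dioxane closes when the hemiformal oxygen attacks that benzylic carbon on the same face as the new C–C bond, a six-membered closure that is formally a [4+2] addition of the O=CH2–O–CH2+ unit across the alkene. C5 of the dioxane (later C3 of the target) is set by the chiral counter-anion, which selects the alkene face that the oxocarbenium attacks. C4 follows from the E geometry through suprafacial addition, which gives the trans-diequatorial dioxane; this is also the more stable isomer if the C4–O bond ionises reversibly. The step needs regioselectivity, secured by the para-benzyloxy group of ring B against the mesyloxy, meta-methoxy and meta-bromo groups of ring A, and enantiofacial selectivity, which rests on the catalyst alone and is the uncertain point. Only C5 is carried into the target, because C4 is reset in step 7.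

Step 6
Reactants: 8 2-[(4R,5R)-4-(4-benzyloxy-3-methoxyphenyl)-1,3-dioxan-5-yl]-4-bromo-6-methoxyphenyl methanesulfonate
Product: 9 2-[(4R,5R)-4-(4-benzyloxy-3-methoxyphenyl)-1,3-dioxan-5-yl]-4-bromo-6-methoxyphenol
Conditions: KOH, MeOH–THF–H2O, 65 °C
Reagents that add atoms: none
Why: Base-mediated cleavage of an aryl methanesulfonate (sulfene elimination or attack at sulfur) frees the phenol, while the cyclic formal, the aryl bromide and the benzyl ether are inert to hydroxide.

Step 7
Reactants: 9 2-[(4R,5R)-4-(4-benzyloxy-3-methoxyphenyl)-1,3-dioxan-5-yl]-4-bromo-6-methoxyphenol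
Product: 11 [(2S,3R)-2-(4-benzyloxy-3-methoxyphenyl)-5-bromo-7-methoxy-2,3-dihydro-1-benzofuran-3-yl]methanol, via side-chain hemiformal 10 (not isolated)
Conditions: TsOH·H2O (cat.), CH2Cl2–MeOH, 35 °C
Reagents that add atoms: none
Why: Acid ionises the benzylic C4–O bond of the dioxane to a para-benzyloxybenzyl (quinone-methide-like) cation that the neighbouring phenol captures in an SN1 etherification, the closure long used to make 2-aryl-3-hydroxymethyl-dihydrobenzofurans from benzylic alcohols, while the hemiformal left on the side chain passes its formaldehyde to methanol; C2 should form trans to the fixed C3 substituent because the aryl group avoids the hydroxymethyl arm and the closure is reversible, so either configuration at the former C4 leads to the 2S,3R product.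

Step 8
Reactants: 11 [(2S,3R)-2-(4-benzyloxy-3-methoxyphenyl)-5-bromo-7-methoxy-2,3-dihydro-1-benzofuran-3-yl]methanol
Product: 12 [(2S,3R)-2-(4-benzyloxy-3-methoxyphenyl)-7-methoxy-5-[(trimethylsilyl)ethynyl]-2,3-dihydro-1-benzofuran-3-yl]methanol
Conditions: ethynyltrimethylsilane, Pd(PhCN)2Cl2, tBu3P·HBF4, CuI, iPr2NH, 1,4-dioxane, 40 °C
Reagents that add atoms: ethynyltrimethylsilane, C#C[Si](C)(C)C
Why: A Sonogashira coupling with the electron-rich tri-tert-butylphosphine palladium catalyst allows oxidative addition into the electron-rich aryl bromide under mild conditions that tolerate the free alcohol and touch neither stereocentre.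

Step 9
Reactants: 12 [(2S,3R)-2-(4-benzyloxy-3-methoxyphenyl)-7-methoxy-5-[(trimethylsilyl)ethynyl]-2,3-dihydro-1-benzofuran-3-yl]methanol
Product: 13 [(2S,3R)-2-(4-benzyloxy-3-methoxyphenyl)-5-ethynyl-7-methoxy-2,3-dihydro-1-benzofuran-3-yl]methanol
Conditions: K2CO3, MeOH–THF, rt
Reagents that add atoms: none
Why: Carbonate-mediated methanolysis of the alkynyl C–Si bond (protodesilylation) is fast and leaves every other group untouched.

Step 10
Reactants: 14 eugenol (4-allyl-2-methoxyphenol)
Product: 15 4-(3-hydroxypropyl)-2-methoxyphenol (dihydroconiferyl alcohol)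
Conditions: 9-BBN, THF, 0 °C to rt; then NaOH, H2O2, 0 °C
Reagents that add atoms: hydrogen peroxide, OO
Why: Hydroboration–oxidation with the bulky borane places boron on the terminal carbon of the allyl group (anti-Markovnikov), and the phenol only consumes one equivalent of borane and is regenerated on work-up.

Step 11
Reactants: 15 4-(3-hydroxypropyl)-2-methoxyphenol
Product: 16 4-(3-hydroxypropyl)-2-iodo-6-methoxyphenol
Conditions: NIS, TsOH·H2O (cat.), MeCN, 0 °C
Reagents that add atoms: N-iodosuccinimide, O=C1CCC(=O)N1I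
Why: Electrophilic aromatic iodination is again directed by the free hydroxyl group to its one open ortho position, the para position carrying the side chain.

Step 12
Reactants: 13 [(2S,3R)-2-(4-benzyloxy-3-methoxyphenyl)-5-ethynyl-7-methoxy-2,3-dihydro-1-benzofuran-3-yl]methanol; 16 4-(3-hydroxypropyl)-2-iodo-6-methoxyphenol
Product: 18 3-{2-[(2S,3R)-2-(4-benzyloxy-3-methoxyphenyl)-3-(hydroxymethyl)-7-methoxy-2,3-dihydro-1-benzofuran-5-yl]-7-methoxy-1-benzofuran-5-yl}propan-1-ol, via ortho-alkynylphenol 17 (not isolated)
Conditions: Pd(PPh3)2Cl2, CuI, Et3N, DMF, rt to 70 °C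
Reagents that add atoms: none
Why: Sonogashira coupling of the terminal alkyne with the ortho-iodophenol is followed in the same flask by metal-assisted 5-endo-dig attack of the phenol oxygen on the alkyne, the standard heteroannulation to 2-arylbenzofurans, and no stereocentre is involved.

Step 13
Reactants: 18 3-{2-[(2S,3R)-2-(4-benzyloxy-3-methoxyphenyl)-3-(hydroxymethyl)-7-methoxy-2,3-dihydro-1-benzofuran-5-yl]-7-methoxy-1-benzofuran-5-yl}propan-1-ol
Product: 19 3-{2-[(2S,3R)-2-(4-hydroxy-3-methoxyphenyl)-3-(hydroxymethyl)-7-methoxy-2,3-dihydro-1-benzofuran-5-yl]-7-methoxy-1-benzofuran-5-yl}propan-1-ol (CNP0308311.1)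
Conditions: H2 (1 atm), Pd/C, EtOAc–MeOH, rt
Reagents that add atoms: none
Why: Hydrogenolysis of an aryl benzyl ether over Pd/C is much faster than reduction of the benzofuran C2–C3 bond or cleavage of the cyclic benzylic ether, so brief exposure at atmospheric pressure should free the phenol selectively.

Compound list
1 | 4-(benzyloxy)-3-methoxybenzaldehyde (O-benzylvanillin) | COc1cc(C=O)ccc1OCc1ccccc1 | starting material
2 | 1-(benzyloxy)-4-ethenyl-2-methoxybenzene | COc1cc(C=C)ccc1OCc1ccccc1 | intermediate
3 | 4-bromo-2-methoxyphenol | COc1cc(Br)ccc1O | starting material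
4 | 4-bromo-2-iodo-6-methoxyphenol | COc1cc(Br)cc(I)c1O | intermediate
5 | 4-bromo-2-iodo-6-methoxyphenyl methanesulfonate | COc1cc(Br)cc(I)c1OS(C)(=O)=O | intermediate
6 | 2-[(E)-2-(4-benzyloxy-3-methoxyphenyl)ethenyl]-4-bromo-6-methoxyphenyl methanesulfonate | COc1cc(/C=C/c2cc(Br)cc(OC)c2OS(C)(=O)=O)ccc1OCc1ccccc1 | intermediate
7 | formaldehyde (used as paraformaldehyde) | C=O | starting material
8 | 2-[(4R,5R)-4-(4-benzyloxy-3-methoxyphenyl)-1,3-dioxan-5-yl]-4-bromo-6-methoxyphenyl methanesulfonate | COc1cc([C@@H]2OCOC[C@H]2c2cc(Br)cc(OC)c2OS(C)(=O)=O)ccc1OCc1ccccc1 | intermediate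
9 | 2-[(4R,5R)-4-(4-benzyloxy-3-methoxyphenyl)-1,3-dioxan-5-yl]-4-bromo-6-methoxyphenol | COc1cc([C@@H]2OCOC[C@H]2c2cc(Br)cc(OC)c2O)ccc1OCc1ccccc1 | intermediate
10 | {[(2S,3R)-2-(4-benzyloxy-3-methoxyphenyl)-5-bromo-7-methoxy-2,3-dihydro-1-benzofuran-3-yl]methoxy}methanol | COc1cc([C@H]2Oc3c(OC)cc(Br)cc3[C@@H]2COCO)ccc1OCc1ccccc1 | intermediate
11 | [(2S,3R)-2-(4-benzyloxy-3-methoxyphenyl)-5-bromo-7-methoxy-2,3-dihydro-1-benzofuran-3-yl]methanol | COc1cc([C@H]2Oc3c(OC)cc(Br)cc3[C@@H]2CO)ccc1OCc1ccccc1 | intermediate
12 | [(2S,3R)-2-(4-benzyloxy-3-methoxyphenyl)-7-methoxy-5-[(trimethylsilyl)ethynyl]-2,3-dihydro-1-benzofuran-3-yl]methanol | COc1cc([C@H]2Oc3c(OC)cc(C#C[Si](C)(C)C)cc3[C@@H]2CO)ccc1OCc1ccccc1 | intermediate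
13 | [(2S,3R)-2-(4-benzyloxy-3-methoxyphenyl)-5-ethynyl-7-methoxy-2,3-dihydro-1-benzofuran-3-yl]methanol | COc1cc([C@H]2Oc3c(OC)cc(C#C)cc3[C@@H]2CO)ccc1OCc1ccccc1 | intermediate
14 | eugenol (4-allyl-2-methoxyphenol) | C=CCc1ccc(O)c(OC)c1 | starting material
15 | 4-(3-hydroxypropyl)-2-methoxyphenol | OCCCc1ccc(O)c(OC)c1 | intermediate
16 | 4-(3-hydroxypropyl)-2-iodo-6-methoxyphenol | OCCCc1cc(I)c(O)c(OC)c1 | intermediate
17 | 2-{[(2S,3R)-2-(4-benzyloxy-3-methoxyphenyl)-3-(hydroxymethyl)-7-methoxy-2,3-dihydro-1-benzofuran-5-yl]ethynyl}-4-(3-hydroxypropyl)-6-methoxyphenol | COc1cc([C@H]2Oc3c(OC)cc(C#Cc4cc(CCCO)cc(OC)c4O)cc3[C@@H]2CO)ccc1OCc1ccccc1 | intermediate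
18 | 3-{2-[(2S,3R)-2-(4-benzyloxy-3-methoxyphenyl)-3-(hydroxymethyl)-7-methoxy-2,3-dihydro-1-benzofuran-5-yl]-7-methoxy-1-benzofuran-5-yl}propan-1-ol | COc1cc([C@H]2Oc3c(OC)cc(-c4cc5cc(CCCO)cc(OC)c5o4)cc3[C@@H]2CO)ccc1OCc1ccccc1 | intermediate
19 | 3-{2-[(2S,3R)-2-(4-hydroxy-3-methoxyphenyl)-3-(hydroxymethyl)-7-methoxy-2,3-dihydro-1-benzofuran-5-yl]-7-methoxy-1-benzofuran-5-yl}propan-1-ol | COc1cc([C@H]2Oc3c(OC)cc(-c4cc5cc(CCCO)cc(OC)c5o4)cc3[C@@H]2CO)ccc1O | target

Total step count: 13. Longest linear sequence: 10 steps (steps 2, 3, 4, 5, 6, 7, 8, 9, 12, 13, from 4-bromo-2-methoxyphenol).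

Steps most likely to fail

Step 5. The stilbene may be too large for the confined acid, so that there is no turnover, or it may react through a free benzylic cation outside the chiral pocket, which would give poor enantiofacial selectivity. Hydroxymethylation of the electron-rich ring B and cationic oligomerisation of the stilbene are further risks. The fallback gives up catalyst control and uses known chemistry. It sets out from 6: the classical Prins dioxane synthesis with paraformaldehyde and an achiral strong acid (catalytic TfOH in CH2Cl2, or H2SO4 in acetic acid), established for anethole-type aryl alkenes, should give the racemic trans-dioxane mesylate F1. Its enantiomers are then separated by preparative chromatography on a polysaccharide chiral stationary phase, and the 4R,5R enantiomer re-enters the route as 8.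

Step 7. The benzylic cation may fragment back to stilbene and formaldehyde or lose the proton on C3, either of which would erode the configuration at C3, and the closure may give some cis isomer. The fallback closes the ring by SN2 displacement with inversion instead of through a free cation. It sets out from 8: buffered cleavage of the formal carbon (TMSOTf, 2,2′-bipyridyl, CH2Cl2, 0 °C; then H2O) should give, with retention at the benzylic carbon, the (1R,2R)-1,3-diol mesylate F2. Selective silylation of the primary hydroxyl (TIPSCl, imidazole, DMF) gives the triisopropylsilyl ether mesylate F3, and KOH in MeOH–THF–H2O frees the silyl ether phenol F4. Mitsunobu ring closure (PPh3, DIAD, THF, 0 °C) lets the phenol displace the activated benzylic oxygen with inversion to give the silyl-protected trans-dihydrobenzofuran F5, and TBAF in THF returns to the route at 11.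

Step 12. The terminal alkyne may dimerise oxidatively under copper (Glaser coupling), the free iodophenol may couple slowly as its copper phenoxide, and the ring closure may stall at the alkynylphenol. The fallback separates coupling and ring closure. It sets out from 16 and uses 13: acetylation (Ac2O, pyridine) gives the iodoaryl diacetate F6, and Sonogashira coupling with 13 at room temperature (Pd(PPh3)2Cl2, CuI, Et3N, THF) gives the alkynylaryl diacetate F7. Treatment with K2CO3 in MeOH and then Cs2CO3 in DMF at 60 °C removes both acetates, and the phenoxide closes the furan ring by anionic 5-endo-dig addition, returning to the route at 18.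

Further compounds
F1 | step 5 | racemic trans-dioxane mesylate (1:1 mixture of 8 and its 4S,5S enantiomer) | COc1cc([C@@H]2OCOC[C@H]2c2cc(Br)cc(OC)c2OS(C)(=O)=O)ccc1OCc1ccccc1.COc1cc([C@H]2OCOC[C@@H]2c2cc(Br)cc(OC)c2OS(C)(=O)=O)ccc1OCc1ccccc1
F2 | step 7 | 2-[(1R,2R)-1-(4-benzyloxy-3-methoxyphenyl)-1,3-dihydroxypropan-2-yl]-4-bromo-6-methoxyphenyl methanesulfonate | COc1cc([C@H](O)[C@@H](CO)c2cc(Br)cc(OC)c2OS(C)(=O)=O)ccc1OCc1ccccc1
F3 | step 7 | 2-[(1R,2R)-1-(4-benzyloxy-3-methoxyphenyl)-1-hydroxy-3-(triisopropylsilyloxy)propan-2-yl]-4-bromo-6-methoxyphenyl methanesulfonate | COc1cc([C@H](O)[C@@H](CO[Si](C(C)C)(C(C)C)C(C)C)c2cc(Br)cc(OC)c2OS(C)(=O)=O)ccc1OCc1ccccc1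
F4 | step 7 | 2-[(1R,2R)-1-(4-benzyloxy-3-methoxyphenyl)-1-hydroxy-3-(triisopropylsilyloxy)propan-2-yl]-4-bromo-6-methoxyphenol | COc1cc([C@H](O)[C@@H](CO[Si](C(C)C)(C(C)C)C(C)C)c2cc(Br)cc(OC)c2O)ccc1OCc1ccccc1
F5 | step 7 | {[(2S,3R)-2-(4-benzyloxy-3-methoxyphenyl)-5-bromo-7-methoxy-2,3-dihydro-1-benzofuran-3-yl]methoxy}tri(propan-2-yl)silane | COc1cc([C@H]2Oc3c(OC)cc(Br)cc3[C@@H]2CO[Si](C(C)C)(C(C)C)C(C)C)ccc1OCc1ccccc1
F6 | step 12 | 3-(4-acetoxy-3-iodo-5-methoxyphenyl)propyl acetate | CC(=O)OCCCc1cc(I)c(OC(C)=O)c(OC)c1
F7 | step 12 | 3-(4-acetoxy-3-{[(2S,3R)-2-(4-benzyloxy-3-methoxyphenyl)-3-(hydroxymethyl)-7-methoxy-2,3-dihydro-1-benzofuran-5-yl]ethynyl}-5-methoxyphenyl)propyl acetate | COc1cc([C@H]2Oc3c(OC)cc(C#Cc4cc(CCCOC(C)=O)cc(OC)c4OC(C)=O)cc3[C@@H]2CO)ccc1OCc1ccccc1
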